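**Plan**

1. Cuts, in retrosynthetic order: the acetate; the dihydrofuran O–C15 bond (alkynol cycloisomerisation); the 8,17-epoxide; O9–C13 (epoxide opening); C9–C11 (organocerium addition to a C9 ketone); the C10–C20 bond of the lactone ring; ring B back to a phenol; C4–C5 (enolate arylation); C1–C10 (Suzuki–Miyaura).
2. Enabling feature: the ring-B enone C9(=O)–C10=C5 carries on C4, next to its β-carbon C5, a CH(OMe)2 group (C19). One O–CH3 of this acetal (the future C20) lies 1,5 to C5. On irradiation C5 should take a hydrogen from it, and the biradical should close C10–C20, giving the bridged six-membered acetal ring C10–C20–O–C19–C4–C5 that becomes the 19,20-lactone.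
3. Forward order: arene, then tetralin (ring A closed by asymmetric α-arylation), dearomatisation to the ring-B enone, photochemical closure of the acetal/lactone ring, C6 and C8/C9 adjustment, side chain, tetrahydrofuran, epoxide, dihydrofuran, acetate.
4. Stereochemistry: C4 from the chiral palladium catalyst; C5 and C10 from the same-face delivery of H and C20 from the C4 acetal; C6 by equilibration to the equatorial alcohol; C9 by axial attack on the convex β face; C13 by Sharpless epoxidation followed by inversion; C8 by epoxidation from the convex face.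
5. Numbering is that of labdane: ring A = C1–C5, C10; ring B = C5–C10; C18 = methyl on C4; C19 on C4; C20 on C10; C17 on C8; side chain C11–C16. β is the face of the decalin that carries C20.

Key step: step 8

Assumption: the SMILES is taken as written; it places H-5 on the same face as C19 and C20 (cis-fused rings A/B; 4S,5S,6R,8R,9S,10S,13R), and the route is designed for this isomer.

**Route**

Step 1
Reactants: 1 1-bromo-3-(methoxymethoxy)benzene
Product: 3 1-bromo-2-iodo-3-(methoxymethoxy)benzene, via aryllithium 2 (not isolated)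
Conditions: LiN(i-Pr)2, THF, −78 °C; then I2, −78 °C to rt
Reagents that add atoms: iodine, II
Why: Directed ortho-metalation removes the most acidic proton, the one between Br and the OMOM group, at a temperature where the aryllithium does not lose LiBr, and iodination gives the 1,2,3-trisubstituted arene; no stereocentre.

Step 2
Reactants: 3 1-bromo-2-iodo-3-(methoxymethoxy)benzene; 4 ethyl 2-methylpent-4-enoate (racemic)
Product: 6 ethyl 5-[2-bromo-6-(methoxymethoxy)phenyl]-2-methylpentanoate (racemic), via alkylborane 5 (not isolated)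
Conditions: 9-BBN, THF, rt; then 3, PdCl2(dppf) (5 mol %), K3PO4, DMF–H2O, 50 °C
Reagents that add atoms: none
Why: Anti-Markovnikov hydroboration and B-alkyl Suzuki–Miyaura coupling, which should occur at the C–I bond in preference to the C–Br bond; the ester α-centre is racemic and is erased in step 4.

Step 3
Reactants: 6 ethyl 5-[2-bromo-6-(methoxymethoxy)phenyl]-2-methylpentanoate
Product: 7 5-[2-bromo-6-(methoxymethoxy)phenyl]-2-methylpentanal (racemic)
Conditions: i-Bu2AlH (1.1 equiv), toluene, −78 °C
Reagents that add atoms: none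
Why: Partial ester reduction with i-Bu2AlH stops at the aldehyde because the aluminium hemiacetal is stable at −78 °C; no new stereocentre.

Step 4
Reactants: 7 5-[2-bromo-6-(methoxymethoxy)phenyl]-2-methylpentanal
Product: 8 (S)-5-(methoxymethoxy)-1-methyl-1,2,3,4-tetrahydronaphthalene-1-carbaldehyde
Conditions: Pd(OAc)2 (3 mol %), t-Bu-PHOX (9 mol %), Cs2CO3, DMF, 80 °C
Reagents that add atoms: none
Why: Palladium-catalysed asymmetric intramolecular α-arylation of an α-branched aldehyde closes ring A and creates the quaternary C4 centre, the chiral P,N-ligand selecting the enolate face (the ligand antipode is chosen to give S).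

Step 5
Reactants: 8 (S)-5-(methoxymethoxy)-1-methyl-1,2,3,4-tetrahydronaphthalene-1-carbaldehyde
Product: 10 (S)-5-(dimethoxymethyl)-5-methyl-5,6,7,8-tetrahydronaphthalen-1-ol, via MOM ether acetal 9 (not isolated)
Conditions: HC(OMe)3, HCl (cat., in MeOH), MeOH, rt
Reagents that add atoms: trimethyl orthoformate, COC(OC)OC; methanol, CO
Why: Acid-catalysed acetalisation of the hindered aldehyde, with orthoformate as water scavenger, and methanolysis of the MOM ether by acetal exchange take place under the same conditions; C4 is untouched.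

Step 6
Reactants: 10 (S)-5-(dimethoxymethyl)-5-methyl-5,6,7,8-tetrahydronaphthalen-1-ol
Product: 12 (S)-5-(dimethoxymethyl)-4,4-dimethoxy-5-methyl-5,6,7,8-tetrahydronaphthalen-1(4H)-one, via 4-methoxyphenol 11 (not isolated)
Conditions: PhI(OAc)2 (2.2 equiv), MeOH, 0 °C
Reagents that add atoms: methanol, CO
Why: Hypervalent-iodine oxidative dearomatisation oxidises the phenol twice, methanol adding each time at the para carbon C6, to give the p-quinone monoketal; no new stereocentre.

Step 7
Reactants: 12 (S)-5-(dimethoxymethyl)-4,4-dimethoxy-5-methyl-5,6,7,8-tetrahydronaphthalen-1(4H)-one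
Product: 13 (S)-5-(dimethoxymethyl)-4,4-dimethoxy-5-methyl-3,4,5,6,7,8-hexahydronaphthalen-1(2H)-one
Conditions: H2 (1 atm), RhCl(PPh3)3 (5 mol %), benzene, rt
Reagents that add atoms: none
Why: Homogeneous hydrogenation with RhCl(PPh3)3 is sensitive to alkene substitution and should saturate the disubstituted C7=C8 bond while leaving the tetrasubstituted C5=C10 enone and the allylic ketal intact; no stereocentre.

Step 8
Reactants: 13 (S)-5-(dimethoxymethyl)-4,4-dimethoxy-5-methyl-3,4,5,6,7,8-hexahydronaphthalen-1(2H)-one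
Product: 15 19,20-epoxy-6,6,19ξ-trimethoxy-11,12,13,14,15,16,17-heptanor-5β-labdan-9-one (H-5, C19 and C20 all β), via triplet 1,6-biradical 14 (not isolated)
Conditions: hν (350–366 nm, Pyrex), degassed benzene (0.005 M), rt
Reagents that add atoms: none
Why: Proposed new method: excitation of the ring-B enone and intersystem crossing give the twisted triplet, whose β-carbon C5 has alkyl-radical character and should abstract a hydrogen atom from an O–CH3 group of the C19 acetal through a six-membered transition state (C5, C4, C19, O, CH3, H); the triplet biradical 14 (C20 alkoxymethyl radical and C10 α-keto radical) then recombines after spin inversion to form C10–C20. The closest known reaction type is the intramolecular hydrogen abstraction by the β-carbon of triplet cycloalkenones from a side chain, followed by biradical coupling at the α-carbon; what is new is an acetal methoxy group serving as both hydrogen and carbon donor. The ring closed is the six-membered cyclic acetal C10–C20–O–C19–C4–C5, by radical–radical recombination of a 1,6-biradical at the α-carbon of the former enone, so that both former alkene carbons lie in the new ring, which is bridged across ring A. C5 is set because the hydrogen comes from the acetal on the C19 face, making H-5 cis to C19; C10 is set by the tether, since the C20 radical bound through oxygen to C19 can only reach that same face; C19 becomes an uncontrolled acetal centre that is erased in step 9. The step needs 1,5-hydrogen transfer from the C19 acetal to win over 1,4-transfer from the C6 ketal methoxy groups, over enone photorearrangement and over photolysis of the product ketone; the first is secured by the six- versus five-membered transition state and by the peri strain between the C6 ketal and C4, which holds the larger CH(OMe)2 group pseudoaxial over C5, and the last by irradiating only where the enone absorbs.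

Step 9
Reactants: 15 19,20-epoxy-6,6,19ξ-trimethoxy-11,12,13,14,15,16,17-heptanor-5β-labdan-9-one
Product: 17 6,9-dioxo-11,12,13,14,15,16,17-heptanor-5β-labdan-19,20-olide, via keto lactol 16 (not isolated)
Conditions: CrO3, H2SO4, acetone–H2O, 0 °C
Reagents that add atoms: water, O
Why: Jones oxidation: aqueous acid hydrolyses the C6 ketal and the C19 methyl acetal and hexavalent chromium oxidises the lactol to the δ-lactone, the short exposure at 0 °C being meant to keep C5 (now α to the C6 ketone) from epimerising.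

Step 10
Reactants: 17 6,9-dioxo-11,12,13,14,15,16,17-heptanor-5β-labdan-19,20-olide
Product: 18 6α-hydroxy-9-oxo-11,12,13,14,15,16,17-heptanor-5β-labdan-19,20-olide
Conditions: LiBH(s-Bu)3 (1.05 equiv), THF, −78 °C
Reagents that add atoms: none
Why: Bulky borohydride reduction should be selective for C6, because the C9 ketone is flanked by the quaternary C10 and its equatorial approach is blocked by the axial C1; hydride reaches C6 from the convex β face (the α axial path is blocked 1,3-diaxially by C1), giving the axial 6α-alcohol.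

Step 11
Reactants: 18 6α-hydroxy-9-oxo-11,12,13,14,15,16,17-heptanor-5β-labdan-19,20-olide
Product: 19 6β-hydroxy-9-oxo-11,12,13,14,15,16,17-heptanor-5β-labdan-19,20-olide
Conditions: RuCl(CO)2(η5-C5Ph5) (5 mol %), KOt-Bu (5 mol %), toluene, 25–50 °C
Reagents that add atoms: none
Why: Ruthenium-catalysed hydrogen-transfer epimerisation of a secondary alcohol (reversible β-hydride elimination and re-insertion on the ruthenium alkoxide) should equilibrate C6 to the equatorial 6β-alcohol, since the axial epimer suffers a 1,3-diaxial interaction with C1.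

Step 12
Reactants: 19 6β-hydroxy-9-oxo-11,12,13,14,15,16,17-heptanor-5β-labdan-19,20-olide
Product: 20 6β-hydroxy-9-oxo-11,12,13,14,15,16-hexanor-5β-labd-8(17)-en-19,20-olide
Conditions: (CH2O)n, PhNHMe·CF3CO2H, THF, reflux
Reagents that add atoms: paraformaldehyde (as formaldehyde), C=O
Why: Mannich condensation–elimination (α-methylenation) can only occur at C8, because C10 is quaternary; no stereocentre is formed.

Step 13
Reactants: 21 3-methylideneoxolan-2-one (α-methylene-γ-butyrolactone)
Product: 23 ethyl 4-iodo-2-methylidenebutanoate, via silyl ester 22 (not isolated)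
Conditions: Me3SiI, CH2Cl2, rt; then EtOH, rt
Reagents that add atoms: iodotrimethylsilane, C[Si](C)(C)I; ethanol, CCO
Why: Silyl iodide lactone cleavage by SN2 attack of iodide at the O–CH2 carbon, followed by ethanolysis of the silyl ester to the ω-iodo ester.

Step 14
Reactants: 23 ethyl 4-iodo-2-methylidenebutanoate
Product: 24 4-iodo-2-methylidenebutan-1-ol
Conditions: i-Bu2AlH (2.2 equiv), CH2Cl2, −78 °C
Reagents that add atoms: none
Why: 1,2-Reduction of the acrylate ester to the allylic alcohol with i-Bu2AlH at low temperature, which the primary iodide should survive.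

Step 15
Reactants: 24 4-iodo-2-methylidenebutan-1-ol
Product: 25 tert-butyl[(4-iodo-2-methylidenebutyl)oxy]dimethylsilane
Conditions: TBSCl, imidazole, CH2Cl2, rt
Reagents that add atoms: tert-butyldimethylsilyl chloride, CC(C)(C)[Si](C)(C)Cl
Why: Silyl ether formation masks the hydroxyl proton before the halogen–lithium exchange.

Step 16
Reactants: 20 6β-hydroxy-9-oxo-11,12,13,14,15,16-hexanor-5β-labd-8(17)-en-19,20-olide; 25 tert-butyl[(4-iodo-2-methylidenebutyl)oxy]dimethylsilane
Product: 28 14-[(tert-butyldimethylsilyl)oxy]-6β,9α-dihydroxy-15-nor-5β-labda-8(17),13(16)-dien-19,20-olide, via alkyllithium 26 (not isolated), via organocerium 27 (not isolated)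
Conditions: 25 (3 equiv), t-BuLi, Et2O, −78 °C; CeCl3, THF, −78 °C; then 20, −78 °C
Reagents that add atoms: none
Why: Iodine–lithium exchange, transmetalation to cerium and 1,2-addition to the α-methylene ketone; the organocerium reagent is chosen for ketone 1,2-addition over conjugate addition and lactone attack, and axial attack on the convex β face of C9, anti to the axial C10–C1 bond (Felkin–Anh), should give 9α-OH with C11 β.

Step 17
Reactants: 28 14-[(tert-butyldimethylsilyl)oxy]-6β,9α-dihydroxy-15-nor-5β-labda-8(17),13(16)-dien-19,20-olide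
Product: 29 6β,9α,14-trihydroxy-15-nor-5β-labda-8(17),13(16)-dien-19,20-olide
Conditions: Bu4NF, THF, 0 °C
Reagents that add atoms: none
Why: Fluoride-mediated desilylation of the primary silyl ether; no stereocentre is touched.

Step 18
Reactants: 29 6β,9α,14-trihydroxy-15-nor-5β-labda-8(17),13(16)-dien-19,20-olide
Product: 30 (13S)-13,16-epoxy-6β,9α,14-trihydroxy-15-nor-5β-labd-8(17)-en-19,20-olide
Conditions: Ti(Oi-Pr)4 (10 mol %), L-(+)-diethyl tartrate (12 mol %), t-BuOOH, 4 Å MS, CH2Cl2, −20 °C
Reagents that add atoms: tert-butyl hydroperoxide, CC(C)(C)OO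
Why: Sharpless asymmetric epoxidation of the 2-substituted primary allylic alcohol is reagent-controlled, L-(+)-tartrate delivering oxygen to the face that gives the (13S)-epoxide, and the 8(17)-alkene next to a tertiary alcohol should react far more slowly.

Step 19
Reactants: 30 (13S)-13,16-epoxy-6β,9α,14-trihydroxy-15-nor-5β-labd-8(17)-en-19,20-olide
Product: 32 (13S)-13,16-epoxy-6β,9α-dihydroxy-5β-labd-8(17)-en-14-yn-19,20-olide, via epoxy aldehyde 31 (not isolated)
Conditions: TEMPO (cat.), PhI(OAc)2, NaHCO3, CH2Cl2, rt; then dimethyl (1-diazo-2-oxopropyl)phosphonate, K2CO3, MeOH, 0 °C to rt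
Reagents that add atoms: dimethyl (1-diazo-2-oxopropyl)phosphonate, CC(=O)C(=[N+]=[N-])P(=O)(OC)OC
Why: Nitroxyl-catalysed oxidation is selective for the primary alcohol over the secondary 6-OH, and Seyferth–Gilbert homologation with the Ohira–Bestmann reagent turns the aldehyde carbon C14 into a terminal alkyne; C13 is quaternary and cannot epimerise.

Step 20
Reactants: 32 (13S)-13,16-epoxy-6β,9α-dihydroxy-5β-labd-8(17)-en-14-yn-19,20-olide
Product: 33 (13R)-9α,13-epoxy-6β,16-dihydroxy-5β-labd-8(17)-en-14-yn-19,20-olide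
Conditions: (+)-camphor-10-sulfonic acid (10 mol %), CH2Cl2, 0 °C
Reagents that add atoms: none
Why: Acid-catalysed 5-exo epoxide opening: the tertiary 9-OH attacks the propargylic tertiary carbon C13 with inversion (13S to 13R), closing the tetrahydrofuran and releasing the C16 primary alcohol.

Step 21
Reactants: 33 (13R)-9α,13-epoxy-6β,16-dihydroxy-5β-labd-8(17)-en-14-yn-19,20-olide
Product: 34 (13R)-8β,17:9α,13-diepoxy-6β,16-dihydroxy-5β-labd-14-yn-19,20-olide
Conditions: mCPBA, NaHCO3, CH2Cl2, 0 °C
Reagents that add atoms: 3-chloroperoxybenzoic acid, OOC(=O)c1cccc(Cl)c1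
Why: Peracid epoxidation of the 1,1-disubstituted 8(17)-alkene (the terminal alkyne is inert) should occur from the convex β face, the α face being blocked by the axial C1 of ring A, to give the 8β,17-epoxide.

Step 22
Reactants: 34 (13R)-8β,17:9α,13-diepoxy-6β,16-dihydroxy-5β-labd-14-yn-19,20-olide
Product: 35 (13R)-8β,17:9α,13:15,16-triepoxy-6β-hydroxy-5β-labd-14-en-19,20-olide
Conditions: Mo(CO)6 (30 mol %), Et3N, Et2O, hν (350 nm) to form Mo(CO)5(NEt3); then 34, rt
Reagents that add atoms: none
Why: Molybdenum–vinylidene endo-cycloisomerisation of the homopropargylic alcohol: the terminal alkyne rearranges to a vinylidene on Mo(CO)5, the C16 hydroxyl adds to the carbene carbon C15 and protodemetalation gives the 2,3-dihydrofuran; no stereocentre is affected.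

Step 23
Reactants: 35 (13R)-8β,17:9α,13:15,16-triepoxy-6β-hydroxy-5β-labd-14-en-19,20-olide
Product: 36 (13R)-6β-acetoxy-8β,17:9α,13:15,16-triepoxy-5β-labd-14-en-19,20-olide (target)
Conditions: Ac2O, pyridine, DMAP (cat.), CH2Cl2, rt
Reagents that add atoms: acetic anhydride, CC(=O)OC(C)=O
Why: DMAP-catalysed acetylation of the only remaining hydroxyl group (equatorial 6β-OH) with retention, under basic conditions that the enol ether and the epoxide tolerate.

**Compound list**

1 | 1-bromo-3-(methoxymethoxy)benzene | COCOc1cccc(Br)c1 | starting material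
2 | [2-bromo-6-(methoxymethoxy)phenyl]lithium | COCOc1cccc(Br)c1[Li] | intermediate
3 | 1-bromo-2-iodo-3-(methoxymethoxy)benzene | COCOc1cccc(Br)c1I | intermediate
4 | ethyl 2-methylpent-4-enoate (racemic) | CCOC(=O)C(C)CC=C | starting material
5 | ethyl 5-(9-borabicyclo[3.3.1]nonan-9-yl)-2-methylpentanoate | CCOC(=O)C(C)CCCB1C2CCCC1CCC2 | intermediate
6 | ethyl 5-[2-bromo-6-(methoxymethoxy)phenyl]-2-methylpentanoate (racemic) | CCOC(=O)C(C)CCCc1c(Br)cccc1OCOC | intermediate
7 | 5-[2-bromo-6-(methoxymethoxy)phenyl]-2-methylpentanal (racemic) | O=CC(C)CCCc1c(Br)cccc1OCOC | intermediate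
8 | (S)-5-(methoxymethoxy)-1-methyl-1,2,3,4-tetrahydronaphthalene-1-carbaldehyde | c1ccc(OCOC)c2CCC[C@](C)(C=O)c12 | intermediate
9 | (S)-1-(dimethoxymethyl)-5-(methoxymethoxy)-1-methyl-1,2,3,4-tetrahydronaphthalene | c1ccc(OCOC)c2CCC[C@](C)(C(OC)OC)c12 | intermediate
10 | (S)-5-(dimethoxymethyl)-5-methyl-5,6,7,8-tetrahydronaphthalen-1-ol | c1ccc(O)c2CCC[C@](C)(C(OC)OC)c12 | intermediate
11 | (S)-5-(dimethoxymethyl)-4-methoxy-5-methyl-5,6,7,8-tetrahydronaphthalen-1-ol | COc1ccc(O)c2CCC[C@](C)(C(OC)OC)c12 | intermediate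
12 | (S)-5-(dimethoxymethyl)-4,4-dimethoxy-5-methyl-5,6,7,8-tetrahydronaphthalen-1(4H)-one | COC1(OC)C=CC(=O)C=2CCC[C@](C)(C(OC)OC)C1=2 | intermediate
13 | (S)-5-(dimethoxymethyl)-4,4-dimethoxy-5-methyl-3,4,5,6,7,8-hexahydronaphthalen-1(2H)-one | COC1(OC)CCC(=O)C=2CCC[C@](C)(C(OC)OC)C1=2 | intermediate
14 | triplet 1,6-biradical (C10 α-keto radical, C20 alkoxymethyl radical, H-5 β) | COC1(OC)CCC(=O)[C]2CCC[C@](C)(C(OC)O[CH2])[C@@H]12 | intermediate
15 | 19,20-epoxy-6,6,19ξ-trimethoxy-11,12,13,14,15,16,17-heptanor-5β-labdan-9-one (both C19 epimers) | COC1(OC)CCC(=O)[C@]23CCC[C@](C)(C(OC)OC2)[C@@H]13 | intermediate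
16 | 19,20-epoxy-19ξ-hydroxy-11,12,13,14,15,16,17-heptanor-5β-labdane-6,9-dione | O=C1CCC(=O)[C@]23CCC[C@](C)(C(O)OC2)[C@@H]13 | intermediate
17 | 6,9-dioxo-11,12,13,14,15,16,17-heptanor-5β-labdan-19,20-olide (4S,5S,10S) | O=C1CCC(=O)[C@]23CCC[C@](C)(C(=O)OC2)[C@@H]13 | intermediate
18 | 6α-hydroxy-9-oxo-11,12,13,14,15,16,17-heptanor-5β-labdan-19,20-olide | O[C@H]1CCC(=O)[C@]23CCC[C@](C)(C(=O)OC2)[C@@H]13 | intermediate
19 | 6β-hydroxy-9-oxo-11,12,13,14,15,16,17-heptanor-5β-labdan-19,20-olide | O[C@@H]1CCC(=O)[C@]23CCC[C@](C)(C(=O)OC2)[C@@H]13 | intermediate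
20 | 6β-hydroxy-9-oxo-11,12,13,14,15,16-hexanor-5β-labd-8(17)-en-19,20-olide | O[C@@H]1CC(=C)C(=O)[C@]23CCC[C@](C)(C(=O)OC2)[C@@H]13 | intermediate
21 | 3-methylideneoxolan-2-one | C=C1CCOC1=O | starting material
22 | trimethylsilyl 4-iodo-2-methylidenebutanoate | C=C(CCI)C(=O)O[Si](C)(C)C | intermediate
23 | ethyl 4-iodo-2-methylidenebutanoate | CCOC(=O)C(=C)CCI | intermediate
24 | 4-iodo-2-methylidenebutan-1-ol | OCC(=C)CCI | intermediate
25 | tert-butyl[(4-iodo-2-methylidenebutyl)oxy]dimethylsilane | C=C(CCI)CO[Si](C)(C)C(C)(C)C | intermediate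
26 | [3-({[tert-butyl(dimethyl)silyl]oxy}methyl)but-3-en-1-yl]lithium | [Li]CCC(=C)CO[Si](C)(C)C(C)(C)C | intermediate
27 | dichloro[3-({[tert-butyl(dimethyl)silyl]oxy}methyl)but-3-en-1-yl]cerium | Cl[Ce](Cl)CCC(=C)CO[Si](C)(C)C(C)(C)C | intermediate
28 | 14-[(tert-butyldimethylsilyl)oxy]-6β,9α-dihydroxy-15-nor-5β-labda-8(17),13(16)-dien-19,20-olide | O[C@@H]1CC(=C)[C@](O)(CCC(=C)CO[Si](C)(C)C(C)(C)C)[C@]23CCC[C@](C)(C(=O)OC2)[C@@H]13 | intermediate
29 | 6β,9α,14-trihydroxy-15-nor-5β-labda-8(17),13(16)-dien-19,20-olide | O[C@@H]1CC(=C)[C@](O)(CCC(=C)CO)[C@]23CCC[C@](C)(C(=O)OC2)[C@@H]13 | intermediate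
30 | (13S)-13,16-epoxy-6β,9α,14-trihydroxy-15-nor-5β-labd-8(17)-en-19,20-olide | O[C@@H]1CC(=C)[C@](O)(CC[C@]4(CO)CO4)[C@]23CCC[C@](C)(C(=O)OC2)[C@@H]13 | intermediate
31 | (13R)-13,16-epoxy-6β,9α-dihydroxy-14-oxo-15-nor-5β-labd-8(17)-en-19,20-olide | O[C@@H]1CC(=C)[C@](O)(CC[C@]4(C=O)CO4)[C@]23CCC[C@](C)(C(=O)OC2)[C@@H]13 | intermediate
32 | (13S)-13,16-epoxy-6β,9α-dihydroxy-5β-labd-8(17)-en-14-yn-19,20-olide | O[C@@H]1CC(=C)[C@](O)(CC[C@]4(C#C)CO4)[C@]23CCC[C@](C)(C(=O)OC2)[C@@H]13 | intermediate
33 | (13R)-9α,13-epoxy-6β,16-dihydroxy-5β-labd-8(17)-en-14-yn-19,20-olide | O[C@@H]1CC(=C)[C@]2(CC[C@](CO)(C#C)O2)[C@]23CCC[C@](C)(C(=O)OC2)[C@@H]13 | intermediate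
34 | (13R)-8β,17:9α,13-diepoxy-6β,16-dihydroxy-5β-labd-14-yn-19,20-olide | O[C@@H]1C[C@@]2(CO2)[C@]2(CC[C@](CO)(C#C)O2)[C@]23CCC[C@](C)(C(=O)OC2)[C@@H]13 | intermediate
35 | (13R)-8β,17:9α,13:15,16-triepoxy-6β-hydroxy-5β-labd-14-en-19,20-olide | O[C@@H]1C[C@@]2(CO2)[C@]2(CC[C@]3(C=COC3)O2)[C@]23CCC[C@](C)(C(=O)OC2)[C@@H]13 | intermediate
36 | (13R)-6β-acetoxy-8β,17:9α,13:15,16-triepoxy-5β-labd-14-en-19,20-olide (4S,5S,6R,8R,9S,10S,13R) | CC(=O)O[C@@H]1C[C@@]2(CO2)[C@]2(CC[C@]3(C=COC3)O2)[C@]23CCC[C@](C)(C(=O)OC2)[C@@H]13 | target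

**Step count and risks**

Total step count: 23. Longest linear sequence: 20 steps (steps 1–12 and 16–23); the side-chain iodide takes 3 steps (13–15).

Steps most likely to fail:

Step 8 (Proposed new method). The risk is inefficient hydrogen abstraction from the methoxy group, with enone photorearrangement or 1,4-transfer from the C6 ketal taking over. The fallback uses known chemistry, sets out from aldehyde 8 and returns at lactone 17. Pinnick oxidation (NaClO2, NaH2PO4, 2-methylbut-2-ene) gives the carboxylic acid F1, and BnBr with K2CO3 gives the benzyl ester F2. Methanolic HCl removes the MOM group to give the phenol F3, PhI(OAc)2 in methanol gives the quinone monoketal F4, and H2 over RhCl(PPh3)3 gives the enone F5. Hydrogenation with [Ir(cod)(PCy3)(py)]PF6, directed by the ester carbonyl on the C19 face, should add both hydrogens to the β face and give the cis-fused decalone F6. Hydrogenolysis (H2, Pd/C) gives the keto acid F7, and chloromethyl chlorosulfate (NaHCO3, Bu4NHSO4, CH2Cl2–H2O) gives the chloromethyl ester F8. Cs2CO3 in DMF should then form C10–C20 by intramolecular C-alkylation of the equilibrating C9 enolate from the C19 face, giving the lactone ketal F9. Aqueous HCl in THF removes the C6 ketal to give 17.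

Step 11. The risk is hydrogen transfer to the C9 ketone (redox scrambling) or incomplete equilibration at C6. The fallback replaces equilibration by SN2 inversion, from 18 to 19: Mitsunobu reaction (PPh3, diisopropyl azodicarboxylate, 4-nitrobenzoic acid, THF) gives the 6β-(4-nitrobenzoate) F10, and K2CO3 in MeOH cleaves the ester to give 19.

Step 18. The risk is premature opening of the 2,2-disubstituted epoxy alcohol by the tertiary 9-OH before the two CH2–O arms on C13 are differentiated, which would erase the C13 stereocentre. The fallback differentiates the arms first, from 29 to 31. MnO2 in CH2Cl2 oxidises the allylic alcohol to the α-substituted acrolein F11. Amine-catalysed asymmetric nucleophilic epoxidation (a chiral primary amine salt with aqueous H2O2, iminium activation) then gives the epoxy aldehyde 31, and the route resumes with the alkyne-forming half of step 19.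

Further compounds
F1 | step 8 | (S)-5-(methoxymethoxy)-1-methyl-1,2,3,4-tetrahydronaphthalene-1-carboxylic acid | c1ccc(OCOC)c2CCC[C@](C)(C(=O)O)c12
F2 | step 8 | benzyl (S)-5-(methoxymethoxy)-1-methyl-1,2,3,4-tetrahydronaphthalene-1-carboxylate | c1ccc(OCOC)c2CCC[C@](C)(C(=O)OCc3ccccc3)c12
F3 | step 8 | benzyl (S)-5-hydroxy-1-methyl-1,2,3,4-tetrahydronaphthalene-1-carboxylate | c1ccc(O)c2CCC[C@](C)(C(=O)OCc3ccccc3)c12
F4 | step 8 | benzyl (S)-8,8-dimethoxy-1-methyl-5-oxo-1,2,3,4,5,8-hexahydronaphthalene-1-carboxylate | COC1(OC)C=CC(=O)C=2CCC[C@](C)(C(=O)OCc3ccccc3)C1=2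
F5 | step 8 | benzyl (S)-8,8-dimethoxy-1-methyl-5-oxo-1,2,3,4,5,6,7,8-octahydronaphthalene-1-carboxylate | COC1(OC)CCC(=O)C=2CCC[C@](C)(C(=O)OCc3ccccc3)C1=2
F6 | step 8 | benzyl ester of the cis-fused keto acid (H-5 and H-10 β, C6 dimethyl ketal, C9 ketone) | COC1(OC)CCC(=O)[C@H]2CCC[C@](C)(C(=O)OCc3ccccc3)[C@@H]12
F7 | step 8 | cis-fused keto acid (H-5 and H-10 β, C6 dimethyl ketal, C9 ketone, C19 carboxylic acid) | COC1(OC)CCC(=O)[C@H]2CCC[C@](C)(C(=O)O)[C@@H]12
F8 | step 8 | chloromethyl ester of the cis-fused keto acid | COC1(OC)CCC(=O)[C@H]2CCC[C@](C)(C(=O)OCCl)[C@@H]12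
F9 | step 8 | 6,6-dimethoxy-9-oxo-11,12,13,14,15,16,17-heptanor-5β-labdan-19,20-olide | COC1(OC)CCC(=O)[C@]23CCC[C@](C)(C(=O)OC2)[C@@H]13
F10 | step 11 | 6β-(4-nitrobenzoyloxy)-9-oxo-11,12,13,14,15,16,17-heptanor-5β-labdan-19,20-olide | O=C(O[C@@H]1CCC(=O)[C@]23CCC[C@](C)(C(=O)OC2)[C@@H]13)c1ccc(cc1)[N+](=O)[O-]
F11 | step 18 | 6β,9α-dihydroxy-14-oxo-15-nor-5β-labda-8(17),13(16)-dien-19,20-olide | O[C@@H]1CC(=C)[C@](O)(CCC(=C)C=O)[C@]23CCC[C@](C)(C(=O)OC2)[C@@H]13
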